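## Structural features

The target is a heliangolide-type germacranolide: a ten-membered carbocycle (C1–C10, germacrane numbering) fused trans at C6–C7 to an α-methylene γ-lactone (O6–C12(=O)–C11(=C13)–C7). The carbocycle holds a Z trisubstituted alkene C4=C5 flanked by two allylic C–O bonds (C3 isovalerate, C6 lactone oxygen) and a trans 1,10-epoxide (1R,10R), which is the epoxide of an E C1=C10 alkene. C6, C7 and C8 (all R) are contiguous, C3 (S) stands alone, and the C8 ester adds two more stereocentres. That C8 acyl group is (2R,3S)-2,3-dimethyloxirane-2-carboxylate; the unlike descriptors mean cis methyl groups, so it is the epoxide of tiglic (E) acid and not of angelic (Z) acid, and it is built from tiglyl alcohol. Fragile groups are the methylene lactone (Michael acceptor), both oxiranes (acid), the 1(10),4-diene of late intermediates (acid-induced transannular cyclisation, Cope shift on heating) and a free C8 hydroxyl, which can translactonise onto C12. The real difficulty is closing the ten-membered ring with control of C7 and C8 and of both alkene geometries, then telling three ester carbonyls apart. The key step uses the fact that C7 is the β-carbon of the lactone carbonyl C12 and C8 is a carbinol: a C8 ketyl adds to C7 of a butenolide that already carries C6, and the closure is 10-exo-trig, not endo, because C11 stays outside the carbocycle. The open-chain aldehyde 22 and the cyclised lactone 23 were checked centre by centre against the target and are consistent (C6 is S in 22 and R in 23 only through a priority switch). The design of 22 is refined in two ways: the labile β,γ-unsaturated C8 aldehyde is unmasked last, and the isovalerate is installed before the base-sensitive butenolide exists.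

## Logic of the disconnections

**32 ⇒ 31.** The C1–O and C10–O bonds of the ring oxirane are cut. The oxirane is the most acid-labile group of the ring, and the E alkene behind it is the only electron-rich alkene of 31 and a useful conformational constraint earlier. Two stereocentres disappear. The forward epoxidation must be chemoselective over C4=C5 and C11=C13 and face-selective on the macrocycle.

**31 ⇒ 28.** The C11=C13 bond is cut. The methylene lactone is a Michael acceptor and is best made late; the key step delivers C11 as CH2. The forward step must enolise the lactone in the presence of two other esters.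

**28 ⇒ 23 + 26.** The C8–O acyl bond is cut. 23 leaves the key step with only this hydroxyl free, and the two side-chain stereocentres come in convergently. The forward acylation must work on a hindered alcohol and must come before any base can induce translactonisation.

**26 ⇒ 25 ⇒ 24.** The carboxyl oxidation level and the two C–O bonds of the side-chain oxirane are removed. Reagent-controlled epoxidation of an E allylic alcohol sets both centres, and the E geometry of 24 fixes the cis methyl groups. The oxidation must spare the oxirane.

**23 ⇒ 22.** The C7–C8 bond is cut and the ten-membered ring opens. This leaves an open chain with two stereocentres (C3, C6); the forward step makes the ring and C7 and C8 together. It demands a 10-exo-trig radical closure at high dilution, attack anti to the C6 substituent, chelate control at C8 and reduction of the aldehyde before the butenolide.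

**22 ⇒ 21.** Only the oxidation level at C8 changes. The β,γ-unsaturated aldehyde cannot be stored, so the forward oxidation must be mild and come last.

**21 ⇒ 19 ⇒ 17 + 18.** The O6–C12 lactone bond, the Z C7=C11 alkene (back to an alkyne) and the C6–C7 bond are cut. 18 brings C7, C11 and C12 in one step and the C6 carbinol is set by a catalyst; Z-selective semireduction then closes the lactone without base. The demand is enantioface control on a Z enal and a clean semireduction.

**17 ⇒ 16 ⇒ 15 ⇒ 13 + 14.** The oxidation level at C6, two Si–O bonds and the C3–O acyl bond are cut. Early acylation keeps base away from the later butenolide and blocks lactol or furan formation from a Z γ-hydroxy enal; both silyl ethers fall in one step. The allylic oxidation must leave the C8 alcohol alone.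

**13 ⇒ 12 ⇒ 11 ⇒ 4 + 10.** The C3–C4 bond is cut and the C3 centre is traced back through the ketone. Two achiral fragments of similar size are joined, and the centre is then set by reagent control. The coupling must keep the Z geometry and the reduction must be 1,2 and enantioselective.

**10 ⇒ 9 ⇒ 5 + 6.** The C1–C2 bond and the C10–methyl bond are cut. Carbometalation of a terminal alkyne gives the E trisubstituted alkene stereospecifically, and 6 supplies C2 and C3. The demand is syn, regioselective methylmetalation and clean opening of 6.

**4 ⇒ 3 ⇒ 1.** The Si–O bond, the C4–I bond and the C5–H bond are cut. Hydroxyl-directed anti hydrometalation of 1 gives the Z iodide. The demand is complete regiocontrol.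

## Other disconnections considered

**Alternative 1:** The cut is C7–C11, the bond from the ring-fusion carbon to the lactone α-carbon, with O6–C12 already in place as a phosphonoacetate. Forward, base turns the phosphonoacetate of A1 into its carbanion, which opens the trans C7–C8 oxirane at C7 (5-exo-tet, inversion) to give the α-phosphono trans-lactone A2 with the C8 hydroxyl released.
- In its favour: C6, C7 and C8 all descend stereospecifically from one epoxy alcohol, so on stereochemical certainty at C7 and C8 it is better than the chosen plan, whose C8 rests on a chelate.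
- The mechanism is a closed-shell SN2 opening without the redox chemoselectivity questions of SmI2.
- The phosphonate left on C11 allows the methylene to be made by a Horner–Wadsworth–Emmons reaction with formaldehyde under mild base, which is better than the enolate methylenation of step 18.
- Against it here: the step closes only the five-membered ring. The ten-membered ring is still open in A2 and would have to be closed later, for instance at C3–C4 from the alkenyl iodide, where the C3 carbinol would form on the macrocycle without the reagent control of step 7.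
- 6-endo opening at C8 competes, the stabilised carbanion is a weak nucleophile towards a 1,2-disubstituted oxirane, and the free C8 hydroxyl next to the lactone is carried through several steps.
- In step economy the two plans are about equal up to the key step; the alternative is longer after it.

**Alternative 2:** The cut is C8–C9, paired in the retrosynthetic direction with re-forming C1–C6, so that the ten-membered ring contracts to the cyclohexenol A3. Forward, the potassium alkoxide of A3 (KH, 18-crown-6) undergoes a [3,3] shift to the enolate of dienone A4.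
- In its favour: ring expansion avoids end-to-end cyclisation altogether and the anionic oxy-Cope route to cyclodecenones is established, so on reliability of ring formation it is better than the chosen plan.
- The Z alkene comes from the six-membered ring and the E alkene from a chair transition state.
- The carbon framework comes from the chiral pool, so the way to A3 is at least as short as the way to 22.
- Against it here: A4 has neither C11/C12 nor the lactone. A two-carbon unit must be attached at C7 through an enolate that has the C8 ether as a β-leaving group, and the C6 ketone must be reduced with the right sense on a flexible ring.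
- Both protecting groups must be exchanged for esters, and C8 rests on the enol ether geometry and the chair transition state.
- In comparison, the chosen plan sets C6 by a catalyst on an open chain and C7 from C6, which is the stronger position. It needs three steps after the key step; the alternative needs clearly more.

**Alternative 3:** The cut is C9–C10. Forward, SmI2 converts the bromide of A5 into the samarium enolate of the C8 ketone, which adds to the C10 methyl ketone and closes the ring to A6.
- In its favour: Reformatsky closures of medium rings with SmI2 are well documented, so the ring-closing precedent is better than that of step 14; the reagent is the same, so practicality is equal.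
- The trans-lactone with C6 and C7 is in place before closure.
- O1 and O10 are already present, so the ring oxirane could be made by displacement instead of a face-selective epoxidation, which is better than step 19 if C10 forms with the right sense.
- Against it here: A6 needs a stereoselective reduction at C8, and its C10 configuration is uncertain.
- C7 is α to the C8 ketone and the lactone oxygen on C6 is β to it, so epimerisation and β-elimination with lactone opening threaten at the enolate and aldolate stage.
- A5 needs four stereocentres (C1, C3, C6, C7) before ring closure, against two in 22.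
- In step economy the alternative is longer both before and after its key step.

Key step: step 14

Assumptions: 5 and 24 are taken as commercial; in step 11 the (S,S) antipode of ProPhenol is taken to give the (4R) carbinol, to be confirmed by Mosher ester analysis, with the antipodal ligand used otherwise.

## Route

Step 1
Reactants: 1 but-2-yn-1-ol
Product: 3 (Z)-3-iodobut-2-en-1-ol, via cyclic alkenylaluminate 2 (not isolated)
Conditions: NaAlH2(OCH2CH2OMe)2 (Red-Al), THF, 0 °C→rt; then I2, THF, −78 °C→rt
Reagents that add atoms: iodine [I][I]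
Why: Hydroxyl-directed trans-hydroalumination of the propargylic alcohol puts aluminium on C4 and hydride on C5 in a five-membered aluminate, and iodinolysis with retention gives only the Z iodide; this fixes the later Z C4=C5 geometry.

Step 2
Reactants: 3 (Z)-3-iodobut-2-en-1-ol
Product: 4 (Z)-tert-butyl[(3-iodobut-2-en-1-yl)oxy]dimethylsilane
Conditions: TBSCl, imidazole, CH2Cl2, 0 °C→rt
Reagents that add atoms: tert-butyldimethylsilyl chloride CC(C)(C)[Si](C)(C)Cl
Why: Standard silylation of a primary alcohol; a silyl ether is acceptable because the later coupling uses chromium and not an alkenyllithium, so no retro-Brook silyl shift can occur.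

Step 3
Reactants: 5 tert-butyl(but-3-yn-1-yloxy)dimethylsilane; 6 oxirane
Product: 9 (E)-6-(tert-butyldimethylsilyloxy)-4-methylhex-3-en-1-ol, via alkenyldimethylalane 7 (not isolated), via lithium alkenylalanate 8 (not isolated)
Conditions: AlMe3, Cp2ZrCl2 (0.25 equiv), CH2Cl2, 0 °C→rt; volatiles removed; n-BuLi, hexane/THF, −78→0 °C; then 6, 0 °C→rt
Reagents that add atoms: trimethylaluminium C[Al](C)C
Why: Negishi zirconium-catalysed carboalumination adds methyl and aluminium syn across the terminal alkyne with methyl on the internal carbon, which sets the E C1=C10 geometry; the derived alanate opens the unhindered epoxide at carbon with retention of alkene geometry.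

Step 4
Reactants: 9 (E)-6-(tert-butyldimethylsilyloxy)-4-methylhex-3-en-1-ol
Product: 10 (E)-6-(tert-butyldimethylsilyloxy)-4-methylhex-3-enal
Conditions: Dess–Martin periodinane, NaHCO3, CH2Cl2, 0 °C; used crude at once
Reagents that add atoms: none
Why: Dess–Martin oxidation under bicarbonate buffer is mild enough to give the β,γ-unsaturated aldehyde without moving the double bond into conjugation.

Step 5
Reactants: 4 (Z)-tert-butyl[(3-iodobut-2-en-1-yl)oxy]dimethylsilane; 10 (E)-6-(tert-butyldimethylsilyloxy)-4-methylhex-3-enal
Product: 11 rac-(2Z,6E)-1,9-bis(tert-butyldimethylsilyloxy)-3,7-dimethylnona-2,6-dien-4-ol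
Conditions: CrCl2 (4 equiv), NiCl2 (2 mol %), DMSO, rt
Reagents that add atoms: none
Why: Nozaki–Hiyama–Kishi coupling: zerovalent nickel inserts into the C–I bond and transmetalation gives an alkenyl species of trivalent chromium that adds to the aldehyde with retention of the Z geometry; the non-basic medium spares the enolisable aldehyde and both silyl ethers. The carbinol forms racemic and is corrected in steps 6 and 7.

Step 6
Reactants: 11 rac-(2Z,6E)-1,9-bis(tert-butyldimethylsilyloxy)-3,7-dimethylnona-2,6-dien-4-ol
Product: 12 (2Z,6E)-1,9-bis(tert-butyldimethylsilyloxy)-3,7-dimethylnona-2,6-dien-4-one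
Conditions: Dess–Martin periodinane, NaHCO3, CH2Cl2, 0 °C
Reagents that add atoms: none
Why: Dess–Martin oxidation of the allylic alcohol; buffered neutral conditions keep the Z enone and the skipped C1=C10 alkene in place.

Step 7
Reactants: 12 (2Z,6E)-1,9-bis(tert-butyldimethylsilyloxy)-3,7-dimethylnona-2,6-dien-4-one
Product: 13 (2Z,4S,6E)-1,9-bis(tert-butyldimethylsilyloxy)-3,7-dimethylnona-2,6-dien-4-ol
Conditions: (R)-2-methyl-CBS-oxazaborolidine (0.5 equiv), catecholborane, toluene, −78 °C
Reagents that add atoms: none
Why: Corey–Bakshi–Shibata reduction: the α-methyl alkenyl group acts as the large substituent and the CH2 group as the small one, so the (R)-oxazaborolidine should deliver hydride to the face that gives the (4S) alcohol (C3 of the target); catecholborane at low temperature reduces 1,2 and does not hydroborate the alkenes.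

Step 8
Reactants: 13 (2Z,4S,6E)-1,9-bis(tert-butyldimethylsilyloxy)-3,7-dimethylnona-2,6-dien-4-ol; 14 3-methylbutanoyl chloride
Product: 15 (2Z,4S,6E)-1,9-bis(tert-butyldimethylsilyloxy)-3,7-dimethylnona-2,6-dien-4-yl 3-methylbutanoate
Conditions: pyridine, DMAP (cat.), CH2Cl2, 0 °C→rt
Reagents that add atoms: none
Why: Acylation of the secondary allylic alcohol; it is done here so that no base meets the later butenolide and so that the C3 oxygen cannot close onto C6 once that carbon is an aldehyde.

Step 9
Reactants: 15 (2Z,4S,6E)-1,9-bis(tert-butyldimethylsilyloxy)-3,7-dimethylnona-2,6-dien-4-yl 3-methylbutanoate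
Product: 16 (2Z,4S,6E)-1,9-dihydroxy-3,7-dimethylnona-2,6-dien-4-yl 3-methylbutanoate
Conditions: HF·pyridine, pyridine, THF, 0 °C→rt
Reagents that add atoms: none
Why: Fluoride cleavage of both primary silyl ethers in one operation under buffered acidic conditions, under which the allylic ester should neither migrate nor cleave.

Step 10
Reactants: 16 (2Z,4S,6E)-1,9-dihydroxy-3,7-dimethylnona-2,6-dien-4-yl 3-methylbutanoate
Product: 17 (2Z,4S,6E)-9-hydroxy-3,7-dimethyl-1-oxonona-2,6-dien-4-yl 3-methylbutanoate
Conditions: activated MnO2, CH2Cl2, rt, dark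
Reagents that add atoms: none
Why: MnO2 oxidises only the allylic primary alcohol (C6) and leaves the homoallylic C8 alcohol; this reagent normally preserves Z enal geometry, and the acylated C3 oxygen cannot form a lactol or furan.

Step 11
Reactants: 17 (2Z,4S,6E)-9-hydroxy-3,7-dimethyl-1-oxonona-2,6-dien-4-yl 3-methylbutanoate; 18 methyl propiolate
Product: 19 methyl (4R,5Z,7S,9E)-4,12-dihydroxy-6,10-dimethyl-7-(3-methylbutanoyloxy)dodeca-5,9-dien-2-ynoate
Conditions: Me2Zn (4 equiv), (S,S)-ProPhenol (20 mol %), Ph3PO (40 mol %), toluene, 4 °C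
Reagents that add atoms: none
Why: Catalytic asymmetric alkynylation: the dinuclear zinc complex of ProPhenol delivers the zinc acetylide of 18 to one face of the enal, a substrate class for which this catalyst is established; the ligand antipode is chosen for the (4R) carbinol (C6 of the target), and the free hydroxyl and the ester are tolerated.

Step 12
Reactants: 19 methyl (4R,5Z,7S,9E)-4,12-dihydroxy-6,10-dimethyl-7-(3-methylbutanoyloxy)dodeca-5,9-dien-2-ynoate
Product: 21 (1Z,3S,5E)-8-hydroxy-2,6-dimethyl-1-[(2S)-5-oxo-2,5-dihydrofuran-2-yl]octa-1,5-dien-3-yl 3-methylbutanoate, via (Z)-hydroxy enoate 20 (not isolated)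
Conditions: H2 (1 atm), Pd/CaCO3 poisoned with Pb(OAc)2 (Lindlar catalyst), quinoline, EtOAc, rt; then PPTS (cat.), CH2Cl2, rt
Reagents that add atoms: none
Why: Lindlar semihydrogenation stops at the Z enoate, whose γ-hydroxyl closes onto the ester (5-exo-trig) to the butenolide without base; the poisoned catalyst does not reduce trisubstituted alkenes.

Step 13
Reactants: 21 (1Z,3S,5E)-8-hydroxy-2,6-dimethyl-1-[(2S)-5-oxo-2,5-dihydrofuran-2-yl]octa-1,5-dien-3-yl 3-methylbutanoate
Product: 22 (1Z,3S,5E)-2,6-dimethyl-8-oxo-1-[(2S)-5-oxo-2,5-dihydrofuran-2-yl]octa-1,5-dien-3-yl 3-methylbutanoate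
Conditions: Dess–Martin periodinane, NaHCO3, CH2Cl2, 0 °C; short silica pad, used within hours
Reagents that add atoms: none
Why: Dess–Martin oxidation of the remaining primary alcohol under buffer; the β,γ-unsaturated aldehyde is made last and used at once so that the C1=C10 bond does not move into conjugation.

Step 14
Reactants: 22 (1Z,3S,5E)-2,6-dimethyl-8-oxo-1-[(2S)-5-oxo-2,5-dihydrofuran-2-yl]octa-1,5-dien-3-yl 3-methylbutanoate
Product: 23 (3aR,4R,6E,9S,10Z,11aR)-4-hydroxy-6,10-dimethyl-2-oxo-2,3,3a,4,5,8,9,11a-octahydrocyclodeca[b]furan-9-yl 3-methylbutanoate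
Conditions: SmI2 (3 equiv), t-BuOH (2 equiv), THF, 0.002 M, 22 added over 6 h, 0 °C; then aq. potassium sodium tartrate, 0 °C
Reagents that add atoms: none
Why: Proposed new method: electron transfer from SmI2 to the aldehyde gives a C8 ketyl bound to trivalent samarium, which adds to C7, the β-carbon of the butenolide, to give a C11 radical; a second electron turns this into the samarium lactone enolate, which t-BuOH protonates at C11. The closest known reaction type is the SmI2 ketyl–olefin cyclisation of aldehydes onto butenolides and enoates, established for five- to eight-membered rings and intermolecularly, so the ten-membered closure is an extrapolation. The one ring closed is the ten-membered carbocycle, in a 10-exo-trig mode: C7 is attacked and C11 stays outside the new ring, being endocyclic only to the lactone that already exists. C7 is controlled by the C6 stereocentre: attack on the butenolide face anti to the C6 alkenyl group gives the trans ring fusion, which a ten-membered ring can span. C8 is to be controlled by a chelate in which trivalent samarium bridges the ketyl oxygen and the lactone carbonyl in the HMPA-free medium; this is the least secure element. The step needs reduction of the aldehyde in preference to the butenolide, the allylic ester and the alkenes, which the reduction potentials should secure, and it needs ring closure in preference to pinacol coupling or simple reduction. High dilution, slow addition and a weak proton donor serve the second need, together with the Z C4=C5 and E C1=C10 alkenes, which leave only six rotatable bonds between the ketyl and C7. Ketyl formation is reversible and the unactivated alkenes are poor acceptors for the nucleophilic ketyl, so a slow closure should not of itself divert material; a cold quench limits translactonisation of the C8 alkoxide onto C12.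

Step 15
Reactants: 24 (E)-2-methylbut-2-en-1-ol
Product: 25 [(2S,3S)-2,3-dimethyloxiran-2-yl]methanol
Conditions: Ti(OiPr)4 (10 mol %), L-(+)-diethyl tartrate (12 mol %), t-BuOOH, 4 Å sieves, CH2Cl2, −20 °C
Reagents that add atoms: tert-butyl hydroperoxide CC(C)(C)OO
Why: Sharpless asymmetric epoxidation: with L-(+)-diethyl tartrate an E trisubstituted allylic alcohol is epoxidised on the face that gives the (2S,3S) epoxy alcohol, and the E geometry fixes the cis relation of the two methyl groups.

Step 16
Reactants: 25 [(2S,3S)-2,3-dimethyloxiran-2-yl]methanol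
Product: 26 (2R,3S)-2,3-dimethyloxirane-2-carboxylic acid
Conditions: RuCl3·H2O (2 mol %), NaIO4, MeCN/EtOAc/H2O, 0 °C→rt
Reagents that add atoms: sodium periodate [Na+].[O-]I(=O)(=O)=O; water O
Why: RuO4 formed in situ from RuCl3 and NaIO4 oxidises the primary alcohol to the acid without opening the oxirane; the descriptor at C2 changes from S to R only because the priorities change.

Step 17
Reactants: 23 (3aR,4R,6E,9S,10Z,11aR)-4-hydroxy-6,10-dimethyl-2-oxo-2,3,3a,4,5,8,9,11a-octahydrocyclodeca[b]furan-9-yl 3-methylbutanoate; 26 (2R,3S)-2,3-dimethyloxirane-2-carboxylic acid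
Product: 28 (3aR,4R,6E,9S,10Z,11aR)-6,10-dimethyl-9-(3-methylbutanoyloxy)-2-oxo-2,3,3a,4,5,8,9,11a-octahydrocyclodeca[b]furan-4-yl (2R,3S)-2,3-dimethyloxirane-2-carboxylate, via mixed anhydride 27 (not isolated)
Conditions: 26, 2,4,6-trichlorobenzoyl chloride, Et3N, toluene, rt; then 23, DMAP, toluene, rt
Reagents that add atoms: none
Why: Yamaguchi esterification: DMAP attacks the mixed anhydride at the oxirane carbonyl, the aryl carbonyl being shielded by two ortho chlorines, and the acylpyridinium acylates the hindered C8 alcohol. The acid has no α-hydrogen and cannot epimerise, and capping C8 at once removes the danger of translactonisation.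

Step 18
Reactants: 28 (3aR,4R,6E,9S,10Z,11aR)-6,10-dimethyl-9-(3-methylbutanoyloxy)-2-oxo-2,3,3a,4,5,8,9,11a-octahydrocyclodeca[b]furan-4-yl (2R,3S)-2,3-dimethyloxirane-2-carboxylate
Product: 31 (3aR,4R,6E,9S,10Z,11aR)-6,10-dimethyl-3-methylidene-9-(3-methylbutanoyloxy)-2-oxo-2,3,3a,4,5,8,9,11a-octahydrocyclodeca[b]furan-4-yl (2R,3S)-2,3-dimethyloxirane-2-carboxylate, via Mannich base 29 (not isolated), via trimethylammonium iodide 30 (not isolated)
Conditions: LiN(SiMe3)2 (1.05 equiv), THF, −78 °C; CH2=NMe2+ I−, −78→−20 °C; then MeI, MeOH, rt; NaHCO3 aq., CH2Cl2, rt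
Reagents that add atoms: dimethylmethyleneammonium iodide C=[N+](C)C.[I-]
Why: Mannich methylenation: the lactone α-CH2 is several pK units more acidic than the α-CH2 of the hindered isovalerate and the C8 ester has no α-hydrogen, so one equivalent of the amide base should enolise C11 selectively. The enolate is aminomethylated by the iminium salt, and quaternisation followed by mild base eliminates trimethylamine to the exocyclic alkene.

Step 19
Reactants: 31 (3aR,4R,6E,9S,10Z,11aR)-6,10-dimethyl-3-methylidene-9-(3-methylbutanoyloxy)-2-oxo-2,3,3a,4,5,8,9,11a-octahydrocyclodeca[b]furan-4-yl (2R,3S)-2,3-dimethyloxirane-2-carboxylate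
Product: 32 (1R,3S,4Z,6R,7R,8R,10R)-1,10-epoxy-3-(3-methylbutanoyloxy)-8-[(2R,3S)-2,3-dimethyloxirane-2-carbonyloxy]germacra-4,11(13)-dien-12,6-olide (CNP0167461.4)
Conditions: mCPBA (1.05 equiv), NaHCO3, CH2Cl2, 0 °C
Reagents that add atoms: 3-chloroperbenzoic acid OOC(=O)c1cccc(Cl)c1
Why: Prilezhaev epoxidation: the peracid should attack only C1=C10, since C4=C5 is deactivated by two allylic acyloxy groups and the methylene lactone is electron-poor. The E geometry gives the trans oxirane, and attack on the exposed outer face of the ring alkene is expected to give the (1R,10R) isomer.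

## Compound list

1 | but-2-yn-1-ol | CC#CCO | starting material
2 | sodium 2,2-bis(2-methoxyethoxy)-3-methyl-2,5-dihydro-1,2-oxaaluminol-2-uide (cyclic alkenylaluminate) | [Na+].CC1=CCO[Al-]1(OCCOC)OCCOC | intermediate
3 | (Z)-3-iodobut-2-en-1-ol | C/C(I)=C/CO | intermediate
4 | (Z)-tert-butyl[(3-iodobut-2-en-1-yl)oxy]dimethylsilane | C/C(I)=C/CO[Si](C)(C)C(C)(C)C | intermediate
5 | tert-butyl(but-3-yn-1-yloxy)dimethylsilane | C#CCCO[Si](C)(C)C(C)(C)C | starting material
6 | oxirane (ethylene oxide) | C1CO1 | starting material
7 | (E)-[4-(tert-butyldimethylsilyloxy)-2-methylbut-1-en-1-yl]dimethylalane | C[Al](C)/C=C(\C)CCO[Si](C)(C)C(C)(C)C | intermediate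
8 | lithium butyl[(E)-4-(tert-butyldimethylsilyloxy)-2-methylbut-1-en-1-yl]dimethylalanate | [Li+].CCCC[Al-](C)(C)/C=C(\C)CCO[Si](C)(C)C(C)(C)C | intermediate
9 | (E)-6-(tert-butyldimethylsilyloxy)-4-methylhex-3-en-1-ol | OCC/C=C(\C)CCO[Si](C)(C)C(C)(C)C | intermediate
10 | (E)-6-(tert-butyldimethylsilyloxy)-4-methylhex-3-enal | O=CC/C=C(\C)CCO[Si](C)(C)C(C)(C)C | intermediate
11 | rac-(2Z,6E)-1,9-bis(tert-butyldimethylsilyloxy)-3,7-dimethylnona-2,6-dien-4-ol | CC(C)(C)[Si](C)(C)OC/C=C(/C)C(O)C/C=C(\C)CCO[Si](C)(C)C(C)(C)C | intermediate
12 | (2Z,6E)-1,9-bis(tert-butyldimethylsilyloxy)-3,7-dimethylnona-2,6-dien-4-one | CC(C)(C)[Si](C)(C)OC/C=C(/C)C(=O)C/C=C(\C)CCO[Si](C)(C)C(C)(C)C | intermediate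
13 | (2Z,4S,6E)-1,9-bis(tert-butyldimethylsilyloxy)-3,7-dimethylnona-2,6-dien-4-ol | CC(C)(C)[Si](C)(C)OC/C=C(/C)[C@@H](O)C/C=C(\C)CCO[Si](C)(C)C(C)(C)C | intermediate
14 | 3-methylbutanoyl chloride (isovaleryl chloride) | CC(C)CC(Cl)=O | starting material
15 | (2Z,4S,6E)-1,9-bis(tert-butyldimethylsilyloxy)-3,7-dimethylnona-2,6-dien-4-yl 3-methylbutanoate | CC(C)(C)[Si](C)(C)OC/C=C(/C)[C@@H](OC(=O)CC(C)C)C/C=C(\C)CCO[Si](C)(C)C(C)(C)C | intermediate
16 | (2Z,4S,6E)-1,9-dihydroxy-3,7-dimethylnona-2,6-dien-4-yl 3-methylbutanoate | OC/C=C(/C)[C@@H](OC(=O)CC(C)C)C/C=C(\C)CCO | intermediate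
17 | (2Z,4S,6E)-9-hydroxy-3,7-dimethyl-1-oxonona-2,6-dien-4-yl 3-methylbutanoate | O=C/C=C(/C)[C@@H](OC(=O)CC(C)C)C/C=C(\C)CCO | intermediate
18 | methyl propiolate (methyl prop-2-ynoate) | C#CC(=O)OC | starting material
19 | methyl (4R,5Z,7S,9E)-4,12-dihydroxy-6,10-dimethyl-7-(3-methylbutanoyloxy)dodeca-5,9-dien-2-ynoate | COC(=O)C#C[C@H](O)/C=C(/C)[C@@H](OC(=O)CC(C)C)C/C=C(\C)CCO | intermediate
20 | methyl (2Z,4S,5Z,7S,9E)-4,12-dihydroxy-6,10-dimethyl-7-(3-methylbutanoyloxy)dodeca-2,5,9-trienoate | COC(=O)/C=C\[C@H](O)/C=C(/C)[C@@H](OC(=O)CC(C)C)C/C=C(\C)CCO | intermediate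
21 | (1Z,3S,5E)-8-hydroxy-2,6-dimethyl-1-[(2S)-5-oxo-2,5-dihydrofuran-2-yl]octa-1,5-dien-3-yl 3-methylbutanoate | O=C1C=C[C@H](O1)/C=C(/C)[C@@H](OC(=O)CC(C)C)C/C=C(\C)CCO | intermediate
22 | (1Z,3S,5E)-2,6-dimethyl-8-oxo-1-[(2S)-5-oxo-2,5-dihydrofuran-2-yl]octa-1,5-dien-3-yl 3-methylbutanoate (γ-alkenyl butenolide aldehyde) | O=C1C=C[C@H](O1)/C=C(/C)[C@@H](OC(=O)CC(C)C)C/C=C(\C)CC=O | intermediate
23 | (3aR,4R,6E,9S,10Z,11aR)-4-hydroxy-6,10-dimethyl-2-oxo-2,3,3a,4,5,8,9,11a-octahydrocyclodeca[b]furan-9-yl 3-methylbutanoate (trans-fused hydroxy lactone) | O=C1O[C@@H]2/C=C(/C)[C@@H](OC(=O)CC(C)C)C/C=C(\C)C[C@@H](O)[C@H]2C1 | intermediate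
24 | (E)-2-methylbut-2-en-1-ol (tiglyl alcohol) | C/C=C(\C)CO | starting material
25 | [(2S,3S)-2,3-dimethyloxiran-2-yl]methanol | OC[C@]1(C)O[C@H]1C | intermediate
26 | (2R,3S)-2,3-dimethyloxirane-2-carboxylic acid | OC(=O)[C@]1(C)O[C@H]1C | intermediate
27 | (2R,3S)-2,3-dimethyloxirane-2-carboxylic 2,4,6-trichlorobenzoic anhydride | O=C(OC(=O)[C@]1(C)O[C@H]1C)c1c(Cl)cc(Cl)cc1Cl | intermediate
28 | (3aR,4R,6E,9S,10Z,11aR)-6,10-dimethyl-9-(3-methylbutanoyloxy)-2-oxo-2,3,3a,4,5,8,9,11a-octahydrocyclodeca[b]furan-4-yl (2R,3S)-2,3-dimethyloxirane-2-carboxylate | O=C1O[C@@H]2/C=C(/C)[C@@H](OC(=O)CC(C)C)C/C=C(\C)C[C@@H](OC(=O)[C@]3(C)O[C@H]3C)[C@H]2C1 | intermediate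
29 | 3-[(dimethylamino)methyl] derivative of 28 (Mannich base, C11 epimers) | O=C1O[C@@H]2/C=C(/C)[C@@H](OC(=O)CC(C)C)C/C=C(\C)C[C@@H](OC(=O)[C@]3(C)O[C@H]3C)[C@H]2C1CN(C)C | intermediate
30 | 3-[(trimethylammonio)methyl] derivative of 28, iodide | O=C1O[C@@H]2/C=C(/C)[C@@H](OC(=O)CC(C)C)C/C=C(\C)C[C@@H](OC(=O)[C@]3(C)O[C@H]3C)[C@H]2C1C[N+](C)(C)C.[I-] | intermediate
31 | (3aR,4R,6E,9S,10Z,11aR)-6,10-dimethyl-3-methylidene-9-(3-methylbutanoyloxy)-2-oxo-2,3,3a,4,5,8,9,11a-octahydrocyclodeca[b]furan-4-yl (2R,3S)-2,3-dimethyloxirane-2-carboxylate | C=C1C(=O)O[C@@H]2/C=C(/C)[C@@H](OC(=O)CC(C)C)C/C=C(\C)C[C@@H](OC(=O)[C@]3(C)O[C@H]3C)[C@@H]12 | intermediate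
32 | (1R,3S,4Z,6R,7R,8R,10R)-1,10-epoxy-3-(3-methylbutanoyloxy)-8-[(2R,3S)-2,3-dimethyloxirane-2-carbonyloxy]germacra-4,11(13)-dien-12,6-olide (CNP0167461.4) | C=C1C(=O)O[C@@H]2/C=C(/C)[C@@H](OC(=O)CC(C)C)C[C@H]3O[C@]3(C)C[C@@H](OC(=O)[C@]3(C)O[C@H]3C)[C@@H]12 | target

## Step count and least certain steps

Total step count: 19. Longest linear sequence: 15 steps (steps 3–14 and 17–19 from 5; equally steps 1, 2, 5–14 and 17–19 from 1).

**Step 14 (key step, proposed new method).** Most likely to go wrong:
- failure of the ten-membered closure, with the ketyl ending in simple reduction or pinacol dimerisation;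
- reductive opening of the butenolide;
- drift of the C1=C10 bond into conjugation before electron transfer;
- poor facial control at C8;
- translactonisation of the C8 alkoxide onto C12.

The cause is the entropic cost of a ten-membered radical closure, for which there is no precedent.

Fallback (known reaction types only; sets out from 3 and 9, comes back at 28): the C7–C8 bond is made by the intermolecular ketyl–butenolide coupling and the ring is closed at C3–C4 by an intramolecular Nozaki–Hiyama–Kishi reaction.
- MnO2 oxidation of 3 gives (Z)-3-iodobut-2-enal F1.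
- Addition of 18 under the conditions of step 11 gives methyl (4R,5Z)-4-hydroxy-6-iodohept-5-en-2-ynoate F2.
- Semihydrogenation and lactonisation as in step 12 give (5S)-5-[(1Z)-2-iodoprop-1-en-1-yl]furan-2(5H)-one F3.
- Separately, 9 is protected with 4-methoxybenzyl trichloroacetimidate and catalytic acid to the PMB ether F4, desilylated with Bu4NF to the alcohol F5 and oxidised with Dess–Martin periodinane to the aldehyde F6.
- SmI2 with t-BuOH in THF at −78 °C couples F6 with F3, anti to the C6 substituent, to the trans γ-lactone F7; C8 epimers are separated.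
- Yamaguchi esterification with 26 gives the C8 ester F8, DDQ removes the PMB group to give the primary alcohol F9, and Dess–Martin oxidation gives the aldehyde F10.
- CrCl2 with catalytic NiCl2 at high dilution closes the ring to the C3 alcohol F11 (C3 epimers separated); acylation with 14 and pyridine returns to 28.

Poor control at C3 on the macrocycle is the weak point of this fallback.

**Step 18.** Most likely to go wrong: loss of regiocontrol in the enolisation (the isovalerate α-CH2 competes), transfer of the C8 acyl group from oxygen to the C11 enolate carbon through a five-membered transition state, or conjugate addition of amine to the product.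

Fallback (sets out from 22, comes back at 31): the enolate is taken where it is formed regiospecifically.
- The cyclisation of step 14 is run without proton donor and the samarium enolate is trapped with gaseous formaldehyde to give the α-hydroxymethyl lactone diol F12.
- Methanesulfonyl chloride and 2,4,6-collidine at −20 °C sulfonylate the primary hydroxyl to the mesylate F13.
- DBU eliminates it to the 8-hydroxy methylene lactone F14.
- Yamaguchi esterification with 26 as in step 17 gives 31.

**Step 19.** Most likely to go wrong: poor facial selectivity, because the face exposed to the peracid depends on the ring conformer populations; also acid-promoted transannular opening of the new oxirane.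

Fallback (sets out from 31, comes back at 32, no new compound): reagent control replaces substrate control. A Shi epoxidation is used, with the dioxirane from the D-fructose-derived ketone and KHSO5 (Oxone) in buffered MeCN/dimethoxymethane–water at 0 °C. The spiro transition-state model for E trisubstituted alkenes points to the (1R,10R) oxirane.

**Step 11.** Most likely to go wrong: low or reversed enantioface selectivity, because the C3 substituent sits cis to the formyl group on the Z enal; also Z to E isomerisation of the enal under the Lewis-acidic conditions.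

Fallback (sets out from 17, comes back at 19): addition, oxidation and asymmetric reduction replace the catalytic addition.
- LiN(iPr)2 and 18 in THF at −78 °C give the lithium acetylide, which adds to 17 to give the C6-epimeric alcohols F15.
- MnO2 oxidises them to the ynone F16.
- Midland reduction with (R)-Alpine-Borane, in which the alkyne is the small group, gives the (4R) carbinol 19.

## Further compounds

F1 | step 14 | (Z)-3-iodobut-2-enal | C/C(I)=C/C=O
F2 | step 14 | methyl (4R,5Z)-4-hydroxy-6-iodohept-5-en-2-ynoate | COC(=O)C#C[C@H](O)/C=C(/C)I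
F3 | step 14 | (5S)-5-[(1Z)-2-iodoprop-1-en-1-yl]furan-2(5H)-one | O=C1C=C[C@H](O1)/C=C(/C)I
F4 | step 14 | (E)-tert-butyl({6-[(4-methoxybenzyl)oxy]-3-methylhex-3-en-1-yl}oxy)dimethylsilane | COc1ccc(COCC/C=C(\C)CCO[Si](C)(C)C(C)(C)C)cc1
F5 | step 14 | (E)-6-[(4-methoxybenzyl)oxy]-3-methylhex-3-en-1-ol | COc1ccc(COCC/C=C(\C)CCO)cc1
F6 | step 14 | (E)-6-[(4-methoxybenzyl)oxy]-3-methylhex-3-enal | COc1ccc(COCC/C=C(\C)CC=O)cc1
F7 | step 14 | (4R,5S)-4-[(1R,3E)-1-hydroxy-6-(4-methoxybenzyloxy)-3-methylhex-3-en-1-yl]-5-[(1Z)-2-iodoprop-1-en-1-yl]dihydrofuran-2(3H)-one | O=C1O[C@H](/C=C(/C)I)[C@@H]([C@H](O)C/C(C)=C/CCOCc2ccc(OC)cc2)C1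
F8 | step 14 | (2R,3S)-2,3-dimethyloxirane-2-carboxylate ester of F7 at C8 | O=C1O[C@H](/C=C(/C)I)[C@@H]([C@H](OC(=O)[C@]2(C)O[C@H]2C)C/C(C)=C/CCOCc3ccc(OC)cc3)C1
F9 | step 14 | primary alcohol from F8 after removal of the PMB group | O=C1O[C@H](/C=C(/C)I)[C@@H]([C@H](OC(=O)[C@]2(C)O[C@H]2C)C/C(C)=C/CCO)C1
F10 | step 14 | C3 aldehyde from F9 | O=C1O[C@H](/C=C(/C)I)[C@@H]([C@H](OC(=O)[C@]2(C)O[C@H]2C)C/C(C)=C/CC=O)C1
F11 | step 14 | (3aR,4R,6E,9S,10Z,11aR)-9-hydroxy-6,10-dimethyl-2-oxo-2,3,3a,4,5,8,9,11a-octahydrocyclodeca[b]furan-4-yl (2R,3S)-2,3-dimethyloxirane-2-carboxylate | O=C1O[C@@H]2/C=C(/C)[C@@H](O)C/C=C(\C)C[C@@H](OC(=O)[C@]3(C)O[C@H]3C)[C@H]2C1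
F12 | step 18 | 3-(hydroxymethyl) derivative of 23 (C11 epimers) | O=C1O[C@@H]2/C=C(/C)[C@@H](OC(=O)CC(C)C)C/C=C(\C)C[C@@H](O)[C@H]2C1CO
F13 | step 18 | primary methanesulfonate of F12 | O=C1O[C@@H]2/C=C(/C)[C@@H](OC(=O)CC(C)C)C/C=C(\C)C[C@@H](O)[C@H]2C1COS(C)(=O)=O
F14 | step 18 | (3aR,4R,6E,9S,10Z,11aR)-4-hydroxy-6,10-dimethyl-3-methylidene-2-oxo-2,3,3a,4,5,8,9,11a-octahydrocyclodeca[b]furan-9-yl 3-methylbutanoate | C=C1C(=O)O[C@@H]2/C=C(/C)[C@@H](OC(=O)CC(C)C)C/C=C(\C)C[C@@H](O)[C@@H]12
F0 | step 19 | none | none
F15 | step 11 | methyl (4RS,5Z,7S,9E)-4,12-dihydroxy-6,10-dimethyl-7-(3-methylbutanoyloxy)dodeca-5,9-dien-2-ynoate (C4 epimers) | COC(=O)C#CC(O)/C=C(/C)[C@@H](OC(=O)CC(C)C)C/C=C(\C)CCO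
F16 | step 11 | methyl (5Z,7S,9E)-12-hydroxy-6,10-dimethyl-7-(3-methylbutanoyloxy)-4-oxododeca-5,9-dien-2-ynoate | COC(=O)C#CC(=O)/C=C(/C)[C@@H](OC(=O)CC(C)C)C/C=C(\C)CCO
A1 | alternative 1 | (Z)-3-iodo-1-{trans-3-[(E)-5-(tert-butyldimethylsilyloxy)-2-methylpent-2-en-1-yl]oxiran-2-yl}but-2-en-1-yl 2-(diethoxyphosphoryl)acetate (epoxy phosphonoacetate) | CCOP(=O)(OCC)CC(=O)O[C@H](/C=C(/C)I)[C@H]1O[C@@H]1C/C(C)=C/CCO[Si](C)(C)C(C)(C)C
A2 | alternative 1 | α-diethoxyphosphoryl trans-γ-lactone with free C8 hydroxyl, Z alkenyl iodide at C6 and silyl-protected C3 terminus | CCOP(=O)(OCC)C1C(=O)O[C@H](/C=C(/C)I)[C@H]1[C@H](O)C/C(C)=C/CCO[Si](C)(C)C(C)(C)C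
A3 | alternative 2 | (1S,4S,6S)-4-(tert-butyldimethylsilyloxy)-1-[(Z)-2-(4-methoxybenzyloxy)ethenyl]-3-methyl-6-(prop-1-en-2-yl)cyclohex-2-en-1-ol | O[C@@]1(/C=C\OCc2ccc(OC)cc2)C=C(C)[C@@H](O[Si](C)(C)C(C)(C)C)C[C@H]1C(C)=C
A4 | alternative 2 | (2Z,4S,6E,9R)-4-(tert-butyldimethylsilyloxy)-9-(4-methoxybenzyloxy)-3,7-dimethylcyclodeca-2,6-dien-1-one | O=C1/C=C(/C)[C@@H](O[Si](C)(C)C(C)(C)C)C/C=C(\C)C[C@@H](OCc2ccc(OC)cc2)C1
A5 | alternative 3 | trans-4-(2-bromoacetyl)-5-[(1Z,3S,5S)-3-(tert-butyldimethylsilyloxy)-2-methyl-6-oxo-5-(triethylsilyloxy)hept-1-en-1-yl]dihydrofuran-2(3H)-one | O=C1C[C@H](C(=O)CBr)[C@H](O1)/C=C(/C)[C@@H](O[Si](C)(C)C(C)(C)C)C[C@H](O[Si](CC)(CC)CC)C(C)=O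
A6 | alternative 3 | ten-membered trans-lactone with C8 ketone, C10 tertiary alcohol, C1 triethylsilyl ether and C3 tert-butyldimethylsilyl ether | C1C(=O)O[C@@H]2/C=C(/C)[C@@H](O[Si](C)(C)C(C)(C)C)C[C@H](O[Si](CC)(CC)CC)[C@@](O)(C)CC(=O)[C@@H]12
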